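## The problem

Target 20 is a 2,3,4-trisubstituted oxolane (ring A: O1, C2, C3, C4, C5). C2 carries a 4-hydroxy-3,5-dimethoxyphenyl (syringyl) ring, C3 a feruloyloxymethyl arm and C4 a 4-hydroxy-3-methoxybenzyl (guaiacylmethyl) arm, with the configuration (2S,3R,4R): aryl and C3 arm trans, C3 and C4 arms cis. The two aryl groups differ, so the skeleton cannot come from dimerising one C6–C3 unit, and each arm needs its own bond construction. Only C2 needs an outside source of chirality. An aryl group on C2 can direct C3 (trans) and, through the forming ring, C4; the cis relation of the two arms is the less stable one and must be set kinetically. C2 is a benzylic ether carbon on an electron-rich ring: acid can ionise it (epimerisation, ring opening, Friedel–Crafts closure onto the guaiacyl ring) and hydrogenolysis cleaves it. The three phenols and the cinnamate ester (a Michael acceptor, sensitive to base and to hydrogenation) call for late esterification and for protecting groups that leave under near-neutral, non-reductive conditions. The enabling feature is that C5, C4 and the exocyclic CH2 on C4 are the three carbons of an O-allyl group on O1. A radical at C3 can therefore close ring A by 5-exo attack on C4 (bond C3–C4), and the exocyclic radical left behind is where the guaiacyl ring is attached.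

## Retrosynthesis

**Ester bond (O–C=O of the C3 arm): 20 ← 19 ← 15 + 18.** The feruloyl group is removed first. A cinnamate would not survive radical, organozinc and nickel chemistry, so it is attached after the ring is built. This leaves primary alcohol 15 with both phenols silylated, and O-silylated ferulic acid 18. The forward steps are a neutral carbodiimide esterification and a buffered fluoride cleavage of three aryl silyl ethers that spares the ester.

**Silyl differentiation: 15 ← 14.** The three hydroxyls of 14 carry the same silyl group, which keeps the front end simple. The forward step must cleave the one alkyl silyl ether with acid mild enough to spare the two aryl silyl ethers and the C2 benzylic ether.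

**C3–C4 of ring A and CH2–aryl (key cut): 14 ← 9 + 13.** Both bonds lie on the alkene carbons of an allyl ether, so adding a C3 radical and an aryl group across that alkene makes them together. Cutting O1–C2 or C2–C3 instead would leave two or three stereocentres to build in an open chain. This cut leaves iodide 9, whose only controlling centre is the benzylic carbon (the iodo carbon becomes planar), and arylzinc reagent 13. The forward reaction must cyclise before it couples, and the C2 aryl group must set C3 and C4.

**Arylzinc reagent: 13 ← 11 ← 10.** The C–Zn bond comes from the C–Br bond of 11 through the Grignard reagent 12; 11 is the silyl ether of 10. The bromide is para to the silyloxy group, so metalation is not complicated by silyl migration.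

**C–I and O–Si: 9 ← 8 ← 7.** The iodide is made by substitution of the secondary hydroxyl of 8, and 8 by silylation of the primary hydroxyl of diol 7. The configuration at the iodo carbon is irrelevant, so the substitution only has to proceed cleanly.

**Benzylic C–O(allyl): 7 ← 5 + 6.** Opening epoxy alcohol 5 at its benzylic carbon with allyl alcohol 6 forms the ether and the diol in one step. This is shorter than alkylating a preformed benzylic alcohol, which would need a differentiated triol. The forward reaction must be regioselective for the benzylic carbon and must invert it cleanly.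

**Epoxide and chain: 5 ← 4 ← 3 ← 2 ← 1.** Sharpless epoxidation of allylic alcohol 4 sets the single bought stereocentre. Alcohol 4 comes from sinapic acid 1 by esterification (2), phenol silylation (3) and ester reduction.

**Acid partner: 18 ← 16.** Ferulic acid 16 is silylated on both oxygens (17) and the silyl ester is hydrolysed selectively.

## Roads not taken

**Alternative 1:** The cut is at the bonds from C3 and C4 to their exocyclic carbons, on a preformed lactone ring. A vinyl copper reagent would add to enantiopure γ-aryl butenolide A1 anti to the aryl group, and the enolate would condense with silylated vanillin A2 to give benzylidene lactone A3. Merits: a convergent, well-known three-component coupling. The 2,3-trans relation comes from the anti addition, and hydrogenation of the benzylidene from the face away from the C3 arm should give the cis C3/C4 relation reliably. In that last respect it is probably stronger than the radical closure chosen here. Weak points for this target: A3 holds two alkenes that must be told apart (a vinyl group to cleave, a benzylidene to hydrogenate). Its C5 is a lactone carbonyl that must be taken down to CH2, and the usual ionic reduction of a lactol also attacks the electron-rich C2 benzylic ether. A1 needs its own asymmetric synthesis and has an acidic γ-hydrogen that can racemise under the basic cuprate conditions. Against the better C4 control, the chosen plan forms ring A at the final oxidation level with both arms in place in one step from 9 and 13, with no carbonyl to delete and no alkenes to differentiate.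

**Alternative 2:** The cut is at C2–C3 and C4–C5. A carbonyl ylide, made from benzylated syringaldehyde A5 by O-alkylation with silylmethyl triflate A6 and fluoride-induced desilylation, would add across menthyloxyfuranone A4 to give cis-fused bicycle A7. Merits: ring A and three stereocentres arise in one cycloaddition. The cis ring fusion guarantees the C3/C4 cis relation, the exo aryl group gives 2,3-trans, and the acetal auxiliary fixes the absolute sense. In stereocontrol this is equal to or better than the chosen plan. Weak points: non-stabilised ylides of electron-rich aldehydes form and add with modest efficiency and regiocontrol. A4 must come from the less common (1S,2R,5S)-menthyl series. A7 is far from the target at both arms: the lactone carbonyl must be reduced, and the acetal carbon must be turned into CH2–guaiacyl by aryl addition and deoxygenation of a second electron-rich benzylic C–O bond next to the C2 benzylic ether, with no basis for chemoselectivity. The benzyl ether also has to be removed before the cinnamate is introduced. The chosen plan offers less rigid stereocontrol but delivers 14 with both arms finished.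

**Alternative 3:** The cut is at O1–C2. Anodic oxidation of the free syringyl phenol of seco-diol A8 would give a p-quinone methide at C2, which the C5 hydroxyl would capture to give A9. Merits: a biomimetic closure that needs no activating group. A9 already has the primary hydroxyl free and only one silyl ether, so the end game is shorter than from 14 and avoids the selective desilylation of step 11; here this road is better. Weak points: A8 must already carry the C3 and C4 stereocentres and two different benzyl groups, and making it enantioselectively costs more steps than the whole front end to 9. The key step forms only one C–O bond and one stereocentre. The quinone methide can also be captured by the guaiacyl ring (aryltetralin formation) or by solvent. A9 keeps a free phenol para to a more easily oxidised benzylic ether C–H, so over-oxidation is a real risk. The chosen plan answers this with a key step that builds two C–C bonds, the ring and two stereocentres from one Sharpless-derived centre.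

Key step: step 10

Remark on the chemistry: the benzylic carbon of 7, 8 and 9 is R because the neighbouring carbinol or iodo carbon outranks the aryl ring; the same spatial arrangement is named S at C2 of 14–20, where ring carbon C3 ranks below the aryl ring.

Remark on the chemistry: the halide on zinc in 13 is a spectator; the reagent is written as the iodide formed from the Grignard reagent and ZnI2.

## Route

Step 1
Reactants: 1 sinapic acid
Product: 2 methyl sinapate, methyl (E)-3-(4-hydroxy-3,5-dimethoxyphenyl)prop-2-enoate
Conditions: MeOH, H2SO4 (cat.), reflux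
Reagents that add atoms: methanol, CO
Why: Fischer esterification; the hindered phenol and the E-alkene are inert to acid in methanol.

Step 2
Reactants: 2 methyl sinapate
Product: 3 methyl (E)-3-[4-(tert-butyldimethylsilyloxy)-3,5-dimethoxyphenyl]prop-2-enoate
Conditions: TBSCl, imidazole, DMF, rt
Reagents that add atoms: tert-butyldimethylsilyl chloride, CC(C)(C)[Si](C)(C)Cl
Why: Silylation of a phenol with a silyl chloride and imidazole; the 2,6-dimethoxyphenol is hindered but acidic and is silylated in DMF.

Step 3
Reactants: 3 methyl (E)-3-[4-(tert-butyldimethylsilyloxy)-3,5-dimethoxyphenyl]prop-2-enoate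
Product: 4 (E)-3-[4-(tert-butyldimethylsilyloxy)-3,5-dimethoxyphenyl]prop-2-en-1-ol
Conditions: iBu2AlH (2.5 equiv), CH2Cl2, −78 °C; aq. potassium sodium tartrate
Reagents that add atoms: none
Why: 1,2-Reduction of an α,β-unsaturated ester to the allylic alcohol with iBu2AlH; the aryl silyl ether and the E-alkene are stable at −78 °C.

Step 4
Reactants: 4 (E)-3-[4-(tert-butyldimethylsilyloxy)-3,5-dimethoxyphenyl]prop-2-en-1-ol
Product: 5 [(2S,3S)-3-[4-(tert-butyldimethylsilyloxy)-3,5-dimethoxyphenyl]oxiran-2-yl]methanol
Conditions: Ti(OiPr)4 (10 mol%), L-(+)-diisopropyl tartrate (12 mol%), tBuOOH, 4 Å molecular sieves, CH2Cl2, −20 °C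
Reagents that add atoms: tert-butyl hydroperoxide, CC(C)(C)OO
Why: Sharpless asymmetric epoxidation; with the L-(+)-tartrate an E-3-aryl allylic alcohol should give the (2S,3S)-epoxy alcohol, which sets the one stereocentre (C3 here, later C2 of ring A) carried to the target. The two flanking methoxy groups twist the silyloxy group out of conjugation, which should keep the epoxide from ionising if the work-up is kept non-acidic.

Step 5
Reactants: 5 [(2S,3S)-3-[4-(tert-butyldimethylsilyloxy)-3,5-dimethoxyphenyl]oxiran-2-yl]methanol; 6 allyl alcohol
Product: 7 (2S,3R)-3-[4-(tert-butyldimethylsilyloxy)-3,5-dimethoxyphenyl]-3-(prop-2-enyloxy)propane-1,2-diol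
Conditions: 6 (10 equiv), BF3·OEt2 (10 mol%), CH2Cl2, −40 to −20 °C
Reagents that add atoms: none
Why: Lewis acid-catalysed alcoholysis of a 3-aryl-2,3-epoxy alcohol; the alcohol attacks the benzylic carbon anti to the epoxide oxygen, so C3 is inverted to R and C2 is untouched. Low temperature and excess nucleophile should keep the opening invertive; any benzylic epimer is a diastereomer of 7 and can be removed here, before the carbinol centre is erased.

Step 6
Reactants: 7 (2S,3R)-3-[4-(tert-butyldimethylsilyloxy)-3,5-dimethoxyphenyl]-3-(prop-2-enyloxy)propane-1,2-diol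
Product: 8 (1R,2S)-3-(tert-butyldimethylsilyloxy)-1-[4-(tert-butyldimethylsilyloxy)-3,5-dimethoxyphenyl]-1-(prop-2-enyloxy)propan-2-ol
Conditions: TBSCl (1.05 equiv), imidazole, CH2Cl2, 0 °C
Reagents that add atoms: tert-butyldimethylsilyl chloride, CC(C)(C)[Si](C)(C)Cl
Why: Selective silylation of the primary hydroxyl of a 1,2-diol; the secondary hydroxyl next to the benzylic ether carbon reacts much more slowly.

Step 7
Reactants: 8 (1R,2S)-3-(tert-butyldimethylsilyloxy)-1-[4-(tert-butyldimethylsilyloxy)-3,5-dimethoxyphenyl]-1-(prop-2-enyloxy)propan-2-ol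
Product: 9 tert-butyl-[4-[(1R,2R)-3-(tert-butyldimethylsilyloxy)-2-iodo-1-(prop-2-enyloxy)propyl]-2,6-dimethoxyphenoxy]dimethylsilane
Conditions: PPh3, I2, imidazole, toluene, 70 °C
Reagents that add atoms: iodine, II
Why: Appel-type iodination of a secondary alcohol through its alkoxyphosphonium iodide with inversion, giving the (1R,2R)-iodide. The configuration at the iodo carbon does not matter because this carbon becomes a radical in step 10.

Step 8
Reactants: 10 4-bromo-2-methoxyphenol
Product: 11 (4-bromo-2-methoxyphenoxy)(tert-butyl)dimethylsilane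
Conditions: TBSCl, imidazole, DMF, rt
Reagents that add atoms: tert-butyldimethylsilyl chloride, CC(C)(C)[Si](C)(C)Cl
Why: Silylation of a phenol with a silyl chloride and imidazole; the aryl bromide is inert.

Step 9
Reactants: 11 (4-bromo-2-methoxyphenoxy)(tert-butyl)dimethylsilane
Product: 13 [4-(tert-butyldimethylsilyloxy)-3-methoxyphenyl]zinc iodide, via arylmagnesium bromide 12 (not isolated)
Conditions: Mg turnings (I2-activated), THF, 45 °C; then ZnI2 (1.05 equiv), THF, 0 °C to rt; solution titrated and used directly
Reagents that add atoms: zinc iodide, I[Zn]I; magnesium, [Mg] (retained only in intermediate 12)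
Why: Grignard formation followed by transmetalation to zinc. The bromide is para to the silyloxy group, so no silyl shift to carbon can occur, and no alkyl halide by-product is formed that could compete in step 10.

Step 10
Reactants: 9 tert-butyl-[4-[(1R,2R)-3-(tert-butyldimethylsilyloxy)-2-iodo-1-(prop-2-enyloxy)propyl]-2,6-dimethoxyphenoxy]dimethylsilane; 13 [4-(tert-butyldimethylsilyloxy)-3-methoxyphenyl]zinc iodide
Product: 14 (2S,3R,4R)-2-[4-(tert-butyldimethylsilyloxy)-3,5-dimethoxyphenyl]-3-[(tert-butyldimethylsilyloxy)methyl]-4-[[4-(tert-butyldimethylsilyloxy)-3-methoxyphenyl]methyl]oxolane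
Conditions: 13 (1.6 equiv), NiBr2(dme) (5 mol%; dme = MeOCH2CH2OMe), 2,2':6',2''-terpyridine (6 mol%), THF/NMP, rt
Reagents that add atoms: none
Why: Nickel-catalysed radical cyclisation/Negishi-type cross-coupling: a terpyridine-bound monovalent nickel aryl species, formed from NiBr2(dme), the ligand and 13, should reduce the C–I bond of 9 by single-electron transfer and release the secondary C3 radical and a divalent aryl nickel iodide. The radical closes ring A by 5-exo-trig attack on the internal carbon of the allyl ether (C3–C4); at a few mol% of nickel this unimolecular step is orders of magnitude faster than bimolecular capture of the secondary radical, so ring closure precedes coupling. The exocyclic primary radical then adds to the divalent aryl nickel complex, and reductive elimination from the trivalent alkyl(aryl) nickel species forms the CH2–aryl bond and returns monovalent nickel, which is re-arylated by 13. The closest known reaction type is the nickel–terpyridine cyclisation/arylzinc coupling of β-halo ethers of allyl alcohol, secondary iodides flanked by oxygen included, to 3-(arylmethyl)oxolanes. Both new centres are controlled by the C2 aryl group through a chair-like transition state in which it lies pseudo-equatorial: the CH2OTBS arm on the planar radical carbon turns away from it (C3 trans to aryl), and the alkene terminus takes the pseudo-equatorial position, which puts the new C4 arm cis to the C3 arm and trans to the aryl group. The same C3 radical, generated from epoxy ethers with Cp2TiCl (trivalent titanium), is known to close in this 2,3-trans-3,4-cis sense. The step needs a radical and never a carbanion at C3, since a C3–metal bond would expel the β-allyloxy or β-silyloxy group; single-electron activation of the iodide secures this, and the silyl ethers are inert to the arylzinc reagent at room temperature.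

Step 11
Reactants: 14 (2S,3R,4R)-2-[4-(tert-butyldimethylsilyloxy)-3,5-dimethoxyphenyl]-3-[(tert-butyldimethylsilyloxy)methyl]-4-[[4-(tert-butyldimethylsilyloxy)-3-methoxyphenyl]methyl]oxolane
Product: 15 [(2S,3R,4R)-2-[4-(tert-butyldimethylsilyloxy)-3,5-dimethoxyphenyl]-4-[[4-(tert-butyldimethylsilyloxy)-3-methoxyphenyl]methyl]oxolan-3-yl]methanol
Conditions: pyridinium p-toluenesulfonate (0.2 equiv), MeOH/CH2Cl2, rt
Reagents that add atoms: none
Why: Acid-catalysed methanolysis of a primary alkyl silyl ether; aryl silyl ethers are cleaved far more slowly by acid, and this weak acid should not ionise the C2 benzylic ether while both phenols stay silylated.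

Step 12
Reactants: 16 ferulic acid
Product: 18 (E)-3-[4-(tert-butyldimethylsilyloxy)-3-methoxyphenyl]prop-2-enoic acid, via bis-silylated ferulate 17 (not isolated)
Conditions: TBSCl (2.4 equiv), imidazole, DMF, rt; then AcOH/THF/H2O, rt
Reagents that add atoms: tert-butyldimethylsilyl chloride, CC(C)(C)[Si](C)(C)Cl
Why: Exhaustive silylation followed by selective hydrolysis of the silyl ester, which is far more labile to aqueous acid than the aryl silyl ether.

Step 13
Reactants: 15 [(2S,3R,4R)-2-[4-(tert-butyldimethylsilyloxy)-3,5-dimethoxyphenyl]-4-[[4-(tert-butyldimethylsilyloxy)-3-methoxyphenyl]methyl]oxolan-3-yl]methanol; 18 (E)-3-[4-(tert-butyldimethylsilyloxy)-3-methoxyphenyl]prop-2-enoic acid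
Product: 19 [(2S,3R,4R)-2-[4-(tert-butyldimethylsilyloxy)-3,5-dimethoxyphenyl]-4-[[4-(tert-butyldimethylsilyloxy)-3-methoxyphenyl]methyl]oxolan-3-yl]methyl (E)-3-[4-(tert-butyldimethylsilyloxy)-3-methoxyphenyl]prop-2-enoate
Conditions: N,N'-diisopropylcarbodiimide (1.3 equiv), DMAP (20 mol%), CH2Cl2, 0 °C to rt
Reagents that add atoms: none
Why: Steglich esterification under neutral conditions; all phenols are masked, so only the primary alcohol is acylated, and neither the E-alkene nor C2 is disturbed.

Step 14
Reactants: 19 [(2S,3R,4R)-2-[4-(tert-butyldimethylsilyloxy)-3,5-dimethoxyphenyl]-4-[[4-(tert-butyldimethylsilyloxy)-3-methoxyphenyl]methyl]oxolan-3-yl]methyl (E)-3-[4-(tert-butyldimethylsilyloxy)-3-methoxyphenyl]prop-2-enoate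
Product: 20 [(2S,3R,4R)-2-(4-hydroxy-3,5-dimethoxyphenyl)-4-[(4-hydroxy-3-methoxyphenyl)methyl]oxolan-3-yl]methyl (E)-3-(4-hydroxy-3-methoxyphenyl)prop-2-enoate (CNP0289934.1)
Conditions: Bu4NF (3.5 equiv), AcOH (4 equiv), THF, 0 °C
Reagents that add atoms: none
Why: Fluoride cleavage of three aryl silyl ethers; buffering with acetic acid keeps free phenoxide from attacking the cinnamate ester, and no acid strong enough to ionise C2 is present.

## Compound list

1 | sinapic acid, (E)-3-(4-hydroxy-3,5-dimethoxyphenyl)prop-2-enoic acid | COc1cc(/C=C/C(=O)O)cc(OC)c1O | starting material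
2 | methyl sinapate, methyl (E)-3-(4-hydroxy-3,5-dimethoxyphenyl)prop-2-enoate | COC(=O)/C=C/c1cc(OC)c(O)c(OC)c1 | intermediate
3 | methyl (E)-3-[4-(tert-butyldimethylsilyloxy)-3,5-dimethoxyphenyl]prop-2-enoate | COC(=O)/C=C/c1cc(OC)c(O[Si](C)(C)C(C)(C)C)c(OC)c1 | intermediate
4 | (E)-3-[4-(tert-butyldimethylsilyloxy)-3,5-dimethoxyphenyl]prop-2-en-1-ol | OC/C=C/c1cc(OC)c(O[Si](C)(C)C(C)(C)C)c(OC)c1 | intermediate
5 | [(2S,3S)-3-[4-(tert-butyldimethylsilyloxy)-3,5-dimethoxyphenyl]oxiran-2-yl]methanol | OC[C@@H]1O[C@H]1c1cc(OC)c(O[Si](C)(C)C(C)(C)C)c(OC)c1 | intermediate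
6 | allyl alcohol, prop-2-en-1-ol | C=CCO | starting material
7 | (2S,3R)-3-[4-(tert-butyldimethylsilyloxy)-3,5-dimethoxyphenyl]-3-(prop-2-enyloxy)propane-1,2-diol | C=CCO[C@@H]([C@@H](O)CO)c1cc(OC)c(O[Si](C)(C)C(C)(C)C)c(OC)c1 | intermediate
8 | (1R,2S)-3-(tert-butyldimethylsilyloxy)-1-[4-(tert-butyldimethylsilyloxy)-3,5-dimethoxyphenyl]-1-(prop-2-enyloxy)propan-2-ol | C=CCO[C@@H]([C@@H](O)CO[Si](C)(C)C(C)(C)C)c1cc(OC)c(O[Si](C)(C)C(C)(C)C)c(OC)c1 | intermediate
9 | tert-butyl-[4-[(1R,2R)-3-(tert-butyldimethylsilyloxy)-2-iodo-1-(prop-2-enyloxy)propyl]-2,6-dimethoxyphenoxy]dimethylsilane | C=CCO[C@@H]([C@H](I)CO[Si](C)(C)C(C)(C)C)c1cc(OC)c(O[Si](C)(C)C(C)(C)C)c(OC)c1 | intermediate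
10 | 4-bromo-2-methoxyphenol | COc1cc(Br)ccc1O | starting material
11 | (4-bromo-2-methoxyphenoxy)(tert-butyl)dimethylsilane | COc1cc(Br)ccc1O[Si](C)(C)C(C)(C)C | intermediate
12 | [4-(tert-butyldimethylsilyloxy)-3-methoxyphenyl]magnesium bromide (formed in the flask) | COc1cc([Mg]Br)ccc1O[Si](C)(C)C(C)(C)C | intermediate
13 | [4-(tert-butyldimethylsilyloxy)-3-methoxyphenyl]zinc iodide | COc1cc([Zn]I)ccc1O[Si](C)(C)C(C)(C)C | intermediate
14 | (2S,3R,4R)-2-[4-(tert-butyldimethylsilyloxy)-3,5-dimethoxyphenyl]-3-[(tert-butyldimethylsilyloxy)methyl]-4-[[4-(tert-butyldimethylsilyloxy)-3-methoxyphenyl]methyl]oxolane | CC(C)(C)[Si](C)(C)OC[C@H]2[C@@H](Cc3ccc(O[Si](C)(C)C(C)(C)C)c(OC)c3)CO[C@@H]2c2cc(OC)c(O[Si](C)(C)C(C)(C)C)c(OC)c2 | intermediate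
15 | [(2S,3R,4R)-2-[4-(tert-butyldimethylsilyloxy)-3,5-dimethoxyphenyl]-4-[[4-(tert-butyldimethylsilyloxy)-3-methoxyphenyl]methyl]oxolan-3-yl]methanol | OC[C@H]2[C@@H](Cc3ccc(O[Si](C)(C)C(C)(C)C)c(OC)c3)CO[C@@H]2c2cc(OC)c(O[Si](C)(C)C(C)(C)C)c(OC)c2 | intermediate
16 | ferulic acid, (E)-3-(4-hydroxy-3-methoxyphenyl)prop-2-enoic acid | COc1cc(/C=C/C(=O)O)ccc1O | starting material
17 | tert-butyldimethylsilyl (E)-3-[4-(tert-butyldimethylsilyloxy)-3-methoxyphenyl]prop-2-enoate (formed in the flask) | COc1cc(/C=C/C(=O)O[Si](C)(C)C(C)(C)C)ccc1O[Si](C)(C)C(C)(C)C | intermediate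
18 | (E)-3-[4-(tert-butyldimethylsilyloxy)-3-methoxyphenyl]prop-2-enoic acid | COc1cc(/C=C/C(=O)O)ccc1O[Si](C)(C)C(C)(C)C | intermediate
19 | [(2S,3R,4R)-2-[4-(tert-butyldimethylsilyloxy)-3,5-dimethoxyphenyl]-4-[[4-(tert-butyldimethylsilyloxy)-3-methoxyphenyl]methyl]oxolan-3-yl]methyl (E)-3-[4-(tert-butyldimethylsilyloxy)-3-methoxyphenyl]prop-2-enoate | COc1cc(/C=C/C(=O)OC[C@H]2[C@@H](Cc3ccc(O[Si](C)(C)C(C)(C)C)c(OC)c3)CO[C@@H]2c2cc(OC)c(O[Si](C)(C)C(C)(C)C)c(OC)c2)ccc1O[Si](C)(C)C(C)(C)C | intermediate
20 | [(2S,3R,4R)-2-(4-hydroxy-3,5-dimethoxyphenyl)-4-[(4-hydroxy-3-methoxyphenyl)methyl]oxolan-3-yl]methyl (E)-3-(4-hydroxy-3-methoxyphenyl)prop-2-enoate (CNP0289934.1) | COc1cc(/C=C/C(=O)OC[C@H]2[C@@H](Cc3ccc(O)c(OC)c3)CO[C@@H]2c2cc(OC)c(O)c(OC)c2)ccc1O | target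

## Step count and risk

Total step count: 14. Longest linear sequence: 11 steps (steps 1–7, 10, 11, 13 and 14, from sinapic acid 1).

**Step 10 (key step).** The most likely failure is insufficient facial control at C4: the cis preference of a radical carrying a substituent on the radical carbon is only moderate when the acceptor is a terminal alkene, so the C4 epimer may form alongside 14. Less likely are two-electron reduction of the iodide with loss of the β-alkoxy group, and consumption of 13 by homocoupling. Fallback, setting out from 9 and returning at 14: cross-metathesis of 9 with tert-butyl(4-ethenyl-2-methoxyphenoxy)dimethylsilane F1 (from commercial 2-methoxy-4-vinylphenol, TBSCl and imidazole), using the second-generation Grubbs catalyst in CH2Cl2 at 40 °C, places the guaiacyl ring on the alkene and gives the (E)-3-arylallyl ether iodide F2. Treating F2 with (Me3Si)3SiH and AIBN in toluene at 80 °C generates the same C3 radical, which closes 5-exo onto the styrene-type alkene; the benzylic radical is reduced by the silane to give 14. This is the established reductive radical route to 2-aryl-3-(oxymethyl)-4-benzyloxolanes, and the more hindered, more stabilised acceptor usually raises the cis selectivity.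

**Step 5.** The opening may run partly through a benzylic cation, which erodes the configuration of the only bought stereocentre; Lewis acid-induced rearrangement of the epoxide to a carbonyl compound is a second concern. Fallback, setting out from 1 and returning at 8: the phenol is carried as an electron-withdrawing acetate through epoxidation and opening, so that the aryl ring resembles an unactivated phenyl ring and the opening is cleanly invertive. Acetylation (Ac2O, pyridine) gives (E)-3-(4-acetoxy-3,5-dimethoxyphenyl)prop-2-enoic acid F3. SOCl2 converts it into the acid chloride F4, and NaBH4 in ethyl acetate reduces this chemoselectively to 4-[(E)-3-hydroxyprop-1-enyl]-2,6-dimethoxyphenyl acetate F5. Sharpless epoxidation with the same L-(+)-tartrate gives epoxy alcohol acetate F6, and opening with 6 under BF3·OEt2 gives diol acetate F7. K2CO3 in MeOH at 0 °C frees the phenol to give triol F8, and TBSCl (2.2 equiv) with imidazole silylates the phenol and the primary hydroxyl to arrive at 8.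

**Step 7.** Substitution at a secondary carbon flanked by two oxygen-bearing carbons is slow at 70 °C, which leaves room for elimination or for participation of the electron-rich aryl group (aryl shift through a bridged cation). Fallback, setting out from 8 and returning at 9: the alcohol is converted at −40 °C (Tf2O, 2,6-lutidine, CH2Cl2) into the secondary triflate F9, which is displaced without isolation by Bu4NI in toluene between 0 °C and rt. This is an SN2 reaction on a preformed sulfonate below room temperature, as used for hindered carbohydrate positions, and gives 9 with the same inversion.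

**Step 11.** The acid may cleave an aryl silyl ether as well, or ionise the C2 benzylic ether, leading to epimerisation, methanolysis or ring closure onto the guaiacyl ring. Fallback, setting out from 14 and returning at 20: all three silyl groups are removed with Bu4NF/AcOH in THF to give 5-methoxylariciresinol F10. The primary alcohol of F10 is then esterified with unprotected ferulic acid 16 under Mitsunobu conditions (PPh3, diisopropyl azodicarboxylate, THF, 0 °C). Only the carboxylic acid is acidic enough to serve as the nucleophile, so the phenols stay free and 20 is reached directly; steps 12–14 are then not needed.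

## Further compounds

F1 | step 10 | tert-butyl(4-ethenyl-2-methoxyphenoxy)dimethylsilane | C=Cc1ccc(O[Si](C)(C)C(C)(C)C)c(OC)c1
F2 | step 10 | tert-butyl-[4-[(1R,2R)-3-(tert-butyldimethylsilyloxy)-2-iodo-1-[(E)-3-[4-(tert-butyldimethylsilyloxy)-3-methoxyphenyl]prop-2-enoxy]propyl]-2,6-dimethoxyphenoxy]dimethylsilane | COc1cc(/C=C/CO[C@@H]([C@H](I)CO[Si](C)(C)C(C)(C)C)c2cc(OC)c(O[Si](C)(C)C(C)(C)C)c(OC)c2)ccc1O[Si](C)(C)C(C)(C)C
F3 | step 5 | (E)-3-(4-acetoxy-3,5-dimethoxyphenyl)prop-2-enoic acid | CC(=O)Oc1c(OC)cc(/C=C/C(=O)O)cc1OC
F4 | step 5 | (E)-3-(4-acetoxy-3,5-dimethoxyphenyl)prop-2-enoyl chloride | CC(=O)Oc1c(OC)cc(/C=C/C(=O)Cl)cc1OC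
F5 | step 5 | 4-[(E)-3-hydroxyprop-1-enyl]-2,6-dimethoxyphenyl acetate | CC(=O)Oc1c(OC)cc(/C=C/CO)cc1OC
F6 | step 5 | 4-[(2S,3S)-3-(hydroxymethyl)oxiran-2-yl]-2,6-dimethoxyphenyl acetate | OC[C@@H]1O[C@H]1c1cc(OC)c(OC(C)=O)c(OC)c1
F7 | step 5 | 4-[(1R,2S)-2,3-dihydroxy-1-(prop-2-enyloxy)propyl]-2,6-dimethoxyphenyl acetate | C=CCO[C@@H]([C@@H](O)CO)c1cc(OC)c(OC(C)=O)c(OC)c1
F8 | step 5 | (2S,3R)-3-(4-hydroxy-3,5-dimethoxyphenyl)-3-(prop-2-enyloxy)propane-1,2-diol | C=CCO[C@@H]([C@@H](O)CO)c1cc(OC)c(O)c(OC)c1
F9 | step 7 | (1R,2S)-3-(tert-butyldimethylsilyloxy)-1-[4-(tert-butyldimethylsilyloxy)-3,5-dimethoxyphenyl]-1-(prop-2-enyloxy)propan-2-yl trifluoromethanesulfonate | C=CCO[C@@H]([C@@H](OS(=O)(=O)C(F)(F)F)CO[Si](C)(C)C(C)(C)C)c1cc(OC)c(O[Si](C)(C)C(C)(C)C)c(OC)c1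
F10 | step 11 | 5-methoxylariciresinol, 4-[(2S,3R,4R)-4-[(4-hydroxy-3-methoxyphenyl)methyl]-3-(hydroxymethyl)oxolan-2-yl]-2,6-dimethoxyphenol | OC[C@H]2[C@@H](Cc3ccc(O)c(OC)c3)CO[C@@H]2c2cc(OC)c(O)c(OC)c2
A1 | alternative 1 | (S)-5-[4-(tert-butyldimethylsilyloxy)-3,5-dimethoxyphenyl]furan-2(5H)-one | O=C1C=C[C@@H](c2cc(OC)c(O[Si](C)(C)C(C)(C)C)c(OC)c2)O1
A2 | alternative 1 | 4-(tert-butyldimethylsilyloxy)-3-methoxybenzaldehyde | COc1cc(C=O)ccc1O[Si](C)(C)C(C)(C)C
A3 | alternative 1 | (3E,4S,5S)-3-[[4-(tert-butyldimethylsilyloxy)-3-methoxyphenyl]methylidene]-5-[4-(tert-butyldimethylsilyloxy)-3,5-dimethoxyphenyl]-4-ethenyloxolan-2-one | C=C[C@H]2/C(=C\c3ccc(O[Si](C)(C)C(C)(C)C)c(OC)c3)C(=O)O[C@@H]2c2cc(OC)c(O[Si](C)(C)C(C)(C)C)c(OC)c2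
A4 | alternative 2 | (5S)-5-[(1S,2R,5S)-5-methyl-2-(propan-2-yl)cyclohexyl]oxyfuran-2(5H)-one | O=C1C=C[C@@H](O[C@H]2C[C@@H](C)CC[C@@H]2C(C)C)O1
A5 | alternative 2 | 4-(benzyloxy)-3,5-dimethoxybenzaldehyde | COc1cc(C=O)cc(OC)c1OCc1ccccc1
A6 | alternative 2 | (trimethylsilyl)methyl trifluoromethanesulfonate | C[Si](C)(C)COS(=O)(=O)C(F)(F)F
A7 | alternative 2 | cis-fused 6-[4-(benzyloxy)-3,5-dimethoxyphenyl]-4-[(1S,2R,5S)-5-methyl-2-(propan-2-yl)cyclohexyl]oxy-3,7-dioxabicyclo[3.3.0]octan-2-one, aryl exo | O=C1[C@H]2[C@@H]([C@@H](O[C@H]3C[C@@H](C)CC[C@@H]3C(C)C)O1)CO[C@@H]2c1cc(OC)c(OCc2ccccc2)c(OC)c1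
A8 | alternative 3 | (2R,3R)-2-[[4-(tert-butyldimethylsilyloxy)-3-methoxyphenyl]methyl]-3-[(4-hydroxy-3,5-dimethoxyphenyl)methyl]butane-1,4-diol | OC[C@H](Cc1cc(OC)c(O)c(OC)c1)[C@@H](Cc1ccc(O[Si](C)(C)C(C)(C)C)c(OC)c1)CO
A9 | alternative 3 | 4-[(2S,3R,4R)-4-[[4-(tert-butyldimethylsilyloxy)-3-methoxyphenyl]methyl]-3-(hydroxymethyl)oxolan-2-yl]-2,6-dimethoxyphenol | OC[C@H]2[C@@H](Cc3ccc(O[Si](C)(C)C(C)(C)C)c(OC)c3)CO[C@@H]2c2cc(OC)c(O)c(OC)c2
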